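The synthesis rests on disconnecting both pendant indole rings back to acetaldehyde side chains on C2 of the indolin-3-one core. The quaternary C2 is bonded to C3' of two indole rings, and each C3'/C2' pair can be read as the α-carbon and carbonyl carbon of an aldehyde. The C2–C3' bonds are therefore made early, as plain enolate allylations. A twofold Fischer indolization of the N-acetyl 2,2-bis(2-oxoethyl)indolin-3-one with phenylhydrazine then forms C3'–C3a' and N1'–C2' on each arm and closes both pyrrole rings in one operation. Mild base finally removes the acetyl group.

Key step: step 3

Remark on the chemistry: C2 of the target carries two identical indol-3-yl groups, so the compound is achiral and has no enantiomer. The SMILES is taken as it stands and no stereocontrol is planned.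

Step 1
Reactants: 1 1-acetylindolin-3-one; 2 allyl bromide (2.5 equiv)
Product: 4 1-acetyl-2,2-diallylindolin-3-one, via 1-acetyl-2-allylindolin-3-one 3 (not isolated)
Conditions: K2CO3 (3 equiv), DMF, 0 °C → rt, N2
Reagents that add atoms: none
Why: The C2 methylene of 1 is activated by the aryl ketone and the N-acyl group (its enolate is an aromatic 3-oxidoindole), so carbonate should suffice for two successive enolate SN2 C-allylations with the soft allylic bromide, the second one through 3 creating the quaternary C2, while the N-acetyl group blocks N-allylation and survives carbonate in an aprotic solvent.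

Step 2
Reactants: 4 1-acetyl-2,2-diallylindolin-3-one
Product: 6 2,2'-(1-acetyl-3-oxoindoline-2,2-diyl)diacetaldehyde, via bis(1,2,4-trioxolane) ozonide 5 (not isolated)
Conditions: O3, CH2Cl2, −78 °C, then N2 purge; PPh3 (2.2 equiv), −78 °C → rt
Reagents that add atoms: ozone, [O-][O+]=O
Why: Ozonolysis (Criegee mechanism) of the two monosubstituted alkenes should give bis-ozonide 5, which triphenylphosphine reduces to the two aldehydes with release of formaldehyde; the acylated, ketone-bearing benzene ring is inert to ozone at −78 °C, and the neutral work-up spares the β-amido aldehydes from elimination, 6 being washed with water, concentrated cold and used at once.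

Step 3
Reactants: 6 2,2'-(1-acetyl-3-oxoindoline-2,2-diyl)diacetaldehyde; 7 phenylhydrazine (2.3 equiv)
Product: 10 1-acetyl-2,2-di(1H-indol-3-yl)indolin-3-one, via bis(phenylhydrazone) 8 (not isolated), via mono-indole hydrazone 9 (not isolated)
Conditions: 6 added slowly to 7 in EtOH, 0 °C → rt; evaporate; AcOH, 90 °C, N2
Reagents that add atoms: none
Why: Each aldehyde of 6 condenses with 7 to a phenylhydrazone (8), which acid tautomerizes to the ene-hydrazine; after N-protonation a [3,3] sigmatropic shift joins the former aldehyde α-carbon to the ortho carbon of the phenyl ring (C3'–C3a'), rearomatization frees an aniline nitrogen that adds to the iminium carbon (N1'–C2'), and loss of ammonia gives the indole. This is the Fischer indole synthesis as it is known for aldehyde arylhydrazones whose α-CH2 bears a fully substituted carbon, which give 2-unsubstituted 3-tert-alkylindoles; here it should run twice, by way of 9. Each pyrrole ring closes by 5-exo-trig attack of nitrogen on the C=N carbon, its C3'–C3a' bond having been set by the preceding [3,3] shift. No stereocentre is formed, because C2 ends with two identical indolyl groups. Regiochemistry is secured because each aldehyde has a single enolizable carbon and the hydrazine ring is unsubstituted; the aldehydes should react in preference to the C3 ketone, which is an aryl ketone flanked by the quaternary C2, and bridging of both arms by one hydrazine is countered by adding 6 to excess 7 so that 8 is complete before acid is introduced. The N1 acetyl group withholds the N1 lone pair, so hot acetic acid should neither expel N1 from C2 nor drive a C2→C3 1,2-shift to an oxindole.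

Step 4
Reactants: 10 1-acetyl-2,2-di(1H-indol-3-yl)indolin-3-one
Product: 11 2,2-di(1H-indol-3-yl)indolin-3-one (target)
Conditions: K2CO3, MeOH, rt
Reagents that add atoms: none
Why: Base-mediated methanolysis of the amide (N-deacetylation) should be easy because N1 is conjugated through the benzene ring with the C3 ketone, which makes the N-acetyl group imide-like, while the indole N–H groups, the ketone and the quaternary C2 are untouched and no acid is present that could trigger rearrangement.

Compound list
1 | 1-acetylindolin-3-one | CC(=O)N1CC(=O)c2ccccc12 | starting material
2 | allyl bromide | C=CCBr | starting material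
3 | 1-acetyl-2-allylindolin-3-one (racemic) | CC(=O)N1C(CC=C)C(=O)c2ccccc12 | intermediate
4 | 1-acetyl-2,2-diallylindolin-3-one | CC(=O)N1c2ccccc2C(=O)C1(CC=C)CC=C | intermediate
5 | 1-acetyl-2,2-bis(1,2,4-trioxolan-3-ylmethyl)indolin-3-one (bis-ozonide; stereoisomer mixture at the two trioxolane C3 atoms, immaterial) | CC(=O)N1c2ccccc2C(=O)C1(CC1OCOO1)CC1OCOO1 | intermediate
6 | 2,2'-(1-acetyl-3-oxoindoline-2,2-diyl)diacetaldehyde | CC(=O)N1c2ccccc2C(=O)C1(CC=O)CC=O | intermediate
7 | phenylhydrazine | NNc1ccccc1 | starting material
8 | 1-acetyl-2,2-bis[2-(2-phenylhydrazinylidene)ethyl]indolin-3-one (C=N geometry undefined, immaterial) | CC(=O)N1c2ccccc2C(=O)C1(CC=NNc1ccccc1)CC=NNc1ccccc1 | intermediate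
9 | 1-acetyl-2-(1H-indol-3-yl)-2-[2-(2-phenylhydrazinylidene)ethyl]indolin-3-one (racemic; C=N geometry undefined) | CC(=O)N1c2ccccc2C(=O)C1(CC=NNc1ccccc1)c1c[nH]c2ccccc12 | intermediate
10 | 1-acetyl-2,2-di(1H-indol-3-yl)indolin-3-one | CC(=O)N1c2ccccc2C(=O)C1(c1c[nH]c2ccccc12)c1c[nH]c2ccccc12 | intermediate
11 | 2,2-di(1H-indol-3-yl)indolin-3-one, 2,2-bis(3'-indolyl)indoxyl (achiral) | O=C1c2ccccc2NC1(c1c[nH]c2ccccc12)c1c[nH]c2ccccc12 | target

Total step count: 4
Longest linear sequence: 4 steps (1 → 4 → 6 → 10 → 11)

Steps most likely to fail

Step 3 (double Fischer indolization). Three processes may compete with the intended course: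
- One hydrazine nitrogen may bridge both C2 arms in a six-membered cyclocondensation, either before the second hydrazone is in place or by transhydrazonation under acid.
- The N1 amide may be lost by β-elimination from the ene-hydrazine, which opens the five-membered ring.
- The [3,3] shift at the carbon next to the quaternary C2 may be slow, so that the aldehyde-derived ene-hydrazines oligomerize.

The fallback gives up building the indoles and attaches preformed indole twice to C2 as a carbon nucleophile; it sets out from 1 and rejoins the route at 11. α-Bromination of 1 at C2 (Br2, CH2Cl2, 0 °C) should give 1-acetyl-2-bromoindolin-3-one F1, an N-acyl α-bromoamine that ionizes to an N-acyliminium ion. Friedel–Crafts capture by C3 of commercial indole (NaHCO3, CH2Cl2) should give 1-acetyl-2-(1H-indol-3-yl)indolin-3-one F2. Methanolysis of the acetyl group (K2CO3, MeOH) should release 2-(1H-indol-3-yl)indolin-3-one F3, which air should dehydrogenate to the cyclic ketimine 2-(1H-indol-3-yl)-3H-indol-3-one F4 with water as the co-product. Acid-catalysed aza-Friedel–Crafts addition of a second indole to the C2=N bond of this 3H-indol-3-one (AcOH, rt) should then give 11 directly.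

Step 2 (ozonolysis to the dialdehyde). The dialdehyde may be lost during reductive work-up and separation from the phosphine oxide: N1 may be eliminated from the β-amido aldehydes (retro-aza-Michael), the aldehydes may hydrate or oligomerize, or surviving peroxides may over-oxidize them to acids. The fallback splits the cleavage into two stages through a storable polyol; it sets out from 4 and returns at 6. Upjohn dihydroxylation of both alkenes (cat. OsO4, NMO, acetone/H2O) should give 1-acetyl-2,2-bis(2,3-dihydroxypropyl)indolin-3-one F5 as a diastereomer mixture that can be purified and kept. Glycol cleavage with NaIO4 (THF/H2O) just before the hydrazone formation should release 6 beside only filterable iodate and water-soluble formaldehyde.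

Step 1 (double C-allylation). Three processes may interfere:
- The ambident 3-oxidoindole enolate may be allylated on oxygen to give allyl enol ethers.
- The reaction may stall at mono-allyl compound 3, because the second alkylation has to create a quaternary centre.
- Base may remove the N-acetyl group, after which the free indoxyl dimerizes oxidatively to indigo-type dyes.

The fallback replaces the SN2 alkylation by π-allylpalladium chemistry; it sets out from 1 and returns at 4 without any new isolated compound. Tsuji–Trost allylation with allyl methyl carbonate (2.5 equiv) and Pd(PPh3)4 (cat.) in THF at rt → 50 °C, without added base, should deliver both allyl groups to carbon. The stabilized enolate attacks the π-allyl complex as a soft carbon nucleophile, and any O-allyl ether re-ionizes under Pd(0) and is funnelled to the C-allyl ketone.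

Further compounds
F1 | step 3 | 1-acetyl-2-bromoindolin-3-one (racemic) | CC(=O)N1C(Br)C(=O)c2ccccc12
F2 | step 3 | 1-acetyl-2-(1H-indol-3-yl)indolin-3-one (racemic) | CC(=O)N1C(c2c[nH]c3ccccc23)C(=O)c2ccccc12
F3 | step 3 | 2-(1H-indol-3-yl)indolin-3-one (racemic) | O=C1c2ccccc2NC1c1c[nH]c2ccccc12
F4 | step 3 | 2-(1H-indol-3-yl)-3H-indol-3-one | O=C1C(c2c[nH]c3ccccc23)=Nc2ccccc12
F5 | step 2 | 1-acetyl-2,2-bis(2,3-dihydroxypropyl)indolin-3-one (diastereomer mixture) | CC(=O)N1c2ccccc2C(=O)C1(CC(O)CO)CC(O)CO
F0 | step 1 | none | none
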